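Late in the zeta run the readings stop at 96.9 mM after 19 min, and the gamma flask asks about a point further along that curve.

| setting | zeta | eta | delta | beta | gamma |
|---|---|---|---|---|---|
| starting material | 250 mM | 100 mM | 500 mM | 250 mM | 250 mM |
| coupling partner | 300 mM | 150 mM | 300 mM | 300 mM | 300 mM |
| free catalyst | 1.30 mM | 1.30 mM | 1.30 mM | 2.60 mM | 4.50 mM |
| time |  |  |  |  | 19 min |

| zeta run: time / min | zeta run: [target] / mM | eta run: time / min | eta run: [target] / mM | delta run: time / min | delta run: [target] / mM | beta run: time / min | beta run: [target] / mM |
|---|---|---|---|---|---|---|---|
| 0.76 | 6.1 | 0.76 | 0.9 | 0.76 | 8.1 | 0.76 | 7.7 |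
| 1.7 | 12.9 | 1.7 | 4.2 | 1.7 | 18.5 | 1.7 | 17.9 |
| 3.8 | 25.7 | 3.8 | 8.1 | 3.8 | 37.3 | 3.8 | 36.6 |
| 8.5 | 51.3 | 8.5 | 14.9 | 8.5 | 75.4 | 8.5 | 71.6 |
| 19 | 96.9 | 19 | 31.6 | 19 | 138.9 | 19 | 127.9 |

(scatter of a reading: 0.8 mM)

1. apparent order in [starting material] of the starting rate, round the charge of the zeta run (the rate where two percent of its starting material have turned into target) (one fixed amount of target, the same in the runs compared)
2. apparent order in [free catalyst] of the starting rate, round the charge of the zeta run (the rate where two percent of its starting material have turned into target)
3. the eta run starts with 150 mM less of starting material and of coupling partner than the zeta run, and with no target. Compared where both hold the same amount of starting material, once fifteen percent of what the eta run was charged with has turned into target, is the eta run faster, slower or alike (within a tenth)?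
4. target in the gamma run at 19 min, as a share of the starting material charged

- Overall: starting material + coupling partner -> target, with free catalyst as catalyst.
- Constant volume, constant temperature.
- What is held in complexes is read along with the free species.
- An order is taken over about fifteen percent of the charge, up and down.

I reckoned on one rule: flasks with the same charge follow one curve, and more catalyst runs its clock faster. Beta has zeta's charge, and between its readings it passed zeta's 51.3 mM at about 5.77 min, against 8.5 min in zeta, so I read its clock as 1.47 times zeta's. Read as a power, that is an order of 0.558, which gave gamma a factor of 2.00:

gamma at 19 min = zeta at 38.0 min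

Where zeta stands then, I got from a balance. Starting material is the limiting reagent in zeta:

c(starting material) = 250 mM − c(target)
c(coupling partner) = 300 mM − c(target)

The gap between them stays 50.0 mM, and eta was charged with the same gap, 50.0 mM. Once zeta has made 150 mM, it holds eta's charge, so I let eta's curve continue zeta's from there, setting aside the target present.

Beta's last reading, 127.9 mM, falls at 28.0 min on zeta's clock. Its last stretch gives zeta a rate of 3.64 mM min⁻¹, and eta's mean rate up to its reading at 8.5 min is 1.75 mM min⁻¹. Bridging with their mean:

zeta reaches 150 mM at 36.2 min

Continuing at eta's rate gave 153 mM, or 61.3%.

The weak link was the power. I allowed for two paths, one catalysed and one not, whose rates add, since one doubling does not tell that form from a power. A straight line through zeta and beta, taken back to zero free catalyst, leaves half of zeta's rate standing. I took that line and named its result the clock factor 2.16, the zeta minutes that one gamma minute is worth: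

gamma at 19 min = zeta at 41.1 min
c(target) = 159 mM, which is 63.4%

The forecast gave 0.6 for the order in starting material, 0.5 for the order in free catalyst, alike for eta, and 56% for gamma, within 51% to 61%. On eta it said: “At equal starting material the two runs also hold equal coupling partner, so I expect them alike”. My number stood higher than its upper end.

    2 free catalyst ⇌ catalyst dimer, settled at all times (6060 M⁻¹)
    catalyst dimer + starting material + coupling partner → target + catalyst dimer (250.8 M⁻² min⁻¹)
    starting material + coupling partner → target (0.1512 M⁻¹ min⁻¹)
    2 starting material ⇌ idle substrate dimer, settled at all times (11.10 M⁻¹)

The gamma run gave 64.0%, which is 160 mM of target. The order in starting material came to 0.62, and eta came out alike, at a rate ratio of 1.0. The local order in free catalyst came to 0.51, while the best single order over the runs was higher, 0.60. Beta's target reached half of its starting material at 18.3 min, which is 27.0 min on zeta's clock. Divided by the clock factor of 2.16, that puts gamma at the same point at 12.5 min.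

All runs stem from a simulated flask from invented constants, noise included.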